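**Assumption:** the target SMILES has no stereocentres (the molecule is achiral), so "single enantiomer" is taken to mean the compound as drawn and no stereocontrol is needed.

## Retrosynthetic overview

1. Zanthobisquinolone is cut at both C3–CH2 bonds into two molecules of 4-hydroxy-1-methylquinolin-2(1H)-one plus a one-carbon unit; the new step takes that carbon from CO2 (reductive methylene bridging).
2. The monomer quinolone comes from its 3-ethoxycarbonyl derivative by hydrolysis and decarboxylation.
3. That ester comes from N-methylisatoic anhydride and diethyl malonate; the pyridone ring is formed here by C-acylation, CO2 loss and lactamisation.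
4. Ring order: the benzene ring is purchased, the pyridone ring is built in step 1, and the two halves are joined last.

## Route

**Step 1**
Reactants: 1, N-methylisatoic anhydride (1-methyl-2H-3,1-benzoxazine-2,4(1H)-dione); 2, diethyl malonate
Product: 3, ethyl 4-hydroxy-1-methyl-2-oxo-1,2-dihydroquinoline-3-carboxylate
Conditions: NaH (1.2 equiv), 2 (1.5 equiv), DMA, 0 °C then 110 °C, 4 h; aq. HCl work-up
Reagents that add atoms: none (all product atoms come from 1 and 2; CO2 and EtOH are lost)
Why: Isatoic-anhydride quinolone annulation (Coppola type): sodiomalonate C-acylates at the C4 anhydride carbonyl, ring opening and loss of CO2 free the N-methylaniline nitrogen, which lactamises onto one ester; no stereocentre is formed.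

**Step 2**
Reactants: 3, ethyl 4-hydroxy-1-methyl-2-oxo-1,2-dihydroquinoline-3-carboxylate
Product: 4, 4-hydroxy-1-methylquinolin-2(1H)-one
Conditions: 2 M aq. NaOH, reflux, 5 h; then conc. HCl to pH 1, 80 °C (–CO2); filter
Reagents that add atoms: none (C3–H comes from water/acid)
Why: Ester saponification followed by decarboxylation of the vinylogous β-keto acid; the N-methyl lactam and the enol tolerate both the base and the acid.

**Step 3**
Reactants: 4, 4-hydroxy-1-methylquinolin-2(1H)-one (2 equiv); 5, carbon dioxide
Product: 6, zanthobisquinolone (3,3'-methylenebis(4-hydroxy-1-methylquinolin-2(1H)-one)), achiral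
Conditions: CO2 (1 atm), PhSiH3 (0.8 equiv per 4), TBD (10 mol%), MeCN (0.5 M), 50 °C, 16 h; then 1 M HCl/MeOH, rt; filter the precipitate
Reagents that add atoms: carbon dioxide, O=C=O (supplies the bridging CH2 carbon; PhSiH3 supplies only hydride hydrogens)
Why: Proposed new method: TBD deprotonates 4 to a carboxylate-like quinolonate that activates PhSiH3 as a hydridosilicate, which reduces CO2 through silyl formate to the bis(silyl)acetal (formaldehyde oxidation level); this CH2=O equivalent condenses at C3 of 4 (Knoevenagel) to the 3-methylene-quinoline-2,4-dione, a second molecule of 4 adds in a Michael fashion, and the insoluble, doubly hydrogen-bonded (or O-silylated) bis-adduct is protected from over-reduction, helped by the limited silane and the absence of any N–H to divert the C1 unit; the closest known reaction types are the Lewis-base-catalysed CO2/hydrosilane coupling of amines to N–CH2–N aminals and the classical formaldehyde Knoevenagel–Michael dimerisation of 4-hydroxy-2-quinolones, but this C–CH2–C bridging of a heteroaryl enol C–H with CO2 has not been shown.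

## Compound list

1 | N-methylisatoic anhydride | CN1C(=O)OC(=O)c2ccccc21 | starting material
2 | diethyl malonate | CCOC(=O)CC(=O)OCC | starting material
3 | ethyl 4-hydroxy-1-methyl-2-oxo-1,2-dihydroquinoline-3-carboxylate | CCOC(=O)c1c(O)c2ccccc2n(C)c1=O | intermediate
4 | 4-hydroxy-1-methylquinolin-2(1H)-one | Cn1c(=O)cc(O)c2ccccc21 | intermediate
5 | carbon dioxide | O=C=O | starting material (C1 source)
6 | zanthobisquinolone | Cn1c(=O)c(Cc2c(O)c3ccccc3n(C)c2=O)c(O)c2ccccc21 | target

## Summary

Total steps: 3. Longest linear sequence: 3.

Steps most likely to fail, with fallbacks:

1. **Step 3 (proposed new CO2 methylene bridging).** Risks are over-reduction to the 3-methyl quinolone, stalling at the formate/3-formyl level, or silane being consumed by O–H silylation. Fallback (known chemistry): drop the reductive CO2 strategy and use a pre-formed C1 electrophile, condensing 4 (2 equiv) with 37% aqueous formaldehyde (1 equiv) in refluxing EtOH. This is the classical redox-neutral Knoevenagel–Michael reaction, and the product precipitates.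
2. **Step 1 (isatoic anhydride annulation).** Risks are self-condensation or hydrolysis of 1 and incomplete lactamisation. Fallback: build the ring by a different closure: N-methylaniline with Meldrum's acid (neat, 90 °C) gives N-methyl-N-phenylmalonamic acid, and Eaton's reagent (70–80 °C) closes it by intramolecular Friedel–Crafts acylation to give 4 directly.
3. **Step 2 (hydrolysis and decarboxylation).** Risks are incomplete decarboxylation or loss of material as the soluble acid salt. Fallback: avoid the carboxyl group altogether: acetylate methyl N-methylanthranilate (AcCl, pyridine) and cyclise with KOtBu or KHMDS in THF (Dieckmann-type intramolecular Claisen) to give 4 with no decarboxylation needed.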